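**Plan**
Cuts: the C3' phenol is masked as its triflate. Ring C is opened at O1–C8a to a 1,3-diketone. The diketone is cut at C2–C3 into 3,4,5-trimethoxyacetophenone (ring A, C4, C3) and a ring B aldehyde (C2).
Forward: rings A and B are bought. The sequence is triflation, aldol union of C3 with C2, oxidation to the diketone, anodic C–H etherification that closes ring C, and removal of the triflate.
Enabling feature: C8a lies between C4a (which carries the C4 carbonyl) and C8–OMe, and para to C6–OMe. Before closure ring A is a symmetric 3,4,5-trimethoxybenzoyl group, so O1 can bond to either ortho C–H and still give the 6,7,8-trimethoxy, C5–H pattern.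
Stereochemistry: the target has no stereocentre. The carbinol centre made in the aldol step is racemic and is erased by the oxidation.

Key step: step 4

Assumption: the open-chain precursor of the key step is drawn as the 1,3-diketone, although in solution it is mainly the chelated enol; both tautomers count as one compound.

**Route**

Step 1
Reactants: 1 3-hydroxy-4,5-dimethoxybenzaldehyde; 2 trifluoromethanesulfonic anhydride
Product: 3 5-formyl-2,3-dimethoxyphenyl trifluoromethanesulfonate
Conditions: Tf2O, pyridine, CH2Cl2, 0 °C to rt
Reagents that add atoms: trifluoromethanesulfonic anhydride (2), O=S(=O)(OS(=O)(=O)C(F)(F)F)C(F)(F)F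
Why: O-sulfonylation of a phenol with Tf2O and pyridine is the standard aryl triflate synthesis and leaves the aldehyde and the methyl ethers untouched.

Step 2
Reactants: 4 1-(3,4,5-trimethoxyphenyl)ethan-1-one; 3 5-formyl-2,3-dimethoxyphenyl trifluoromethanesulfonate
Product: 6 rac-5-[1-hydroxy-3-oxo-3-(3,4,5-trimethoxyphenyl)propyl]-2,3-dimethoxyphenyl trifluoromethanesulfonate, via lithium 1-(3,4,5-trimethoxyphenyl)ethenolate 5 (not isolated)
Conditions: 4, LiN(SiMe3)2, THF, −78 °C; then 3, −78 °C; AcOH quench at −78 °C
Reagents that add atoms: none
Why: A directed aldol addition of a preformed lithium enolate to a non-enolisable aldehyde is fast at −78 °C and releases no alkoxide, so the triflate sulfur is spared the attack it would risk in an ester Claisen condensation, and the silylamide base is too weak to start an anionic thia-Fries shift; the new carbinol centre forms as a racemate and is removed in step 3.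

Step 3
Reactants: 6 rac-5-[1-hydroxy-3-oxo-3-(3,4,5-trimethoxyphenyl)propyl]-2,3-dimethoxyphenyl trifluoromethanesulfonate
Product: 7 2,3-dimethoxy-5-[3-oxo-3-(3,4,5-trimethoxyphenyl)propanoyl]phenyl trifluoromethanesulfonate
Conditions: IBX, EtOAc, 77 °C
Reagents that add atoms: none
Why: Oxidation of β-hydroxy ketones to β-diketones with suspended IBX is an established alcohol oxidation that does not go on to oxygenate the central carbon and is inert towards aryl methyl ethers and the aryl triflate.

Step 4
Reactants: 7 2,3-dimethoxy-5-[3-oxo-3-(3,4,5-trimethoxyphenyl)propanoyl]phenyl trifluoromethanesulfonate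
Product: 8 2,3-dimethoxy-5-(6,7,8-trimethoxy-4-oxo-4H-chromen-2-yl)phenyl trifluoromethanesulfonate
Conditions: undivided cell, boron-doped diamond anode, Pt cathode, constant current (5 mA cm−2, about 2.2 F mol−1), Bu4NPF6 (0.1 M), dry 1,1,1,3,3,3-hexafluoropropan-2-ol (HFIP), dilute, rt
Reagents that add atoms: none
Why: Proposed new method: anodic removal of one electron from the electron-rich half of 7, the 3,4,5-trimethoxybenzoyl ring in conjugation with the enol, should give a radical cation that HFIP stabilises but does not trap, with much of its positive charge on the ortho carbon that is para to one methoxy group and ortho to another. The enol oxygen on the ring B side bonds to that carbon after rotation about the C3–C4 bond, which the strongly hydrogen-bond-donating solvent eases by loosening the enol chelate, and loss of a second electron and of two protons restores the aromaticity of ring A while the Pt cathode turns the protons into H2 in preference to reducing the carbonyl groups or the triflate. Ring C closes in a six-membered mode by oxygen attack on an sp2 arene carbon (6-exo-trig if counted on the C8a–C8 π bond, 6-endo-trig on C4a–C8a, both allowed), and the central carbon cannot compete because its bond to the same ortho carbon would make a four-membered ring. The closest known reaction types are anodic dehydrogenative C–O cyclisations onto arenes (2-arylbenzoic acids to benzocoumarins, anilides to benzoxazoles) and the oxidant-mediated closure of 2-hydroxybenzophenones onto methoxylated rings to xanthones, none of which uses a diketone enol as the oxygen partner. No stereocentre is formed; the selectivity needed is between the two aryl rings and between the two ortho positions of ring A, where the ortho positions are interchangeable by the local symmetry of the ring and the strongly electron-withdrawing triflate lifts the oxidation potential of ring B well above that of ring A, so closure of the other enol oxygen onto ring B should not compete. Overoxidation is held back by limiting the charge, since O1 of the product is a vinylogous ester oxygen and adds little donor strength to ring A.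

Step 5
Reactants: 8 2,3-dimethoxy-5-(6,7,8-trimethoxy-4-oxo-4H-chromen-2-yl)phenyl trifluoromethanesulfonate
Product: 9 2-(3-hydroxy-4,5-dimethoxyphenyl)-6,7,8-trimethoxy-4H-chromen-4-one (CNP0265341.0)
Conditions: Et4NOH (aq), 1,4-dioxane, rt; then dilute HCl
Reagents that add atoms: none
Why: Hydroxide attacks the sulfur of the aryl triflate (S–O cleavage, a known mild deprotection of phenol triflates) and releases the phenoxide with its original oxygen, while any reversible opening of the pyrone at C2 is undone by the acidic work-up, because the single ring A phenol so exposed can only close back to the same flavone.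

**Compound list**
1 | 3-hydroxy-4,5-dimethoxybenzaldehyde | COc1cc(C=O)cc(O)c1OC | starting material
2 | trifluoromethanesulfonic anhydride | O=S(=O)(OS(=O)(=O)C(F)(F)F)C(F)(F)F | starting material
3 | 5-formyl-2,3-dimethoxyphenyl trifluoromethanesulfonate | COc1cc(C=O)cc(OS(=O)(=O)C(F)(F)F)c1OC | intermediate
4 | 1-(3,4,5-trimethoxyphenyl)ethan-1-one | CC(=O)c1cc(OC)c(OC)c(OC)c1 | starting material
5 | lithium 1-(3,4,5-trimethoxyphenyl)ethenolate | C=C(O[Li])c1cc(OC)c(OC)c(OC)c1 | intermediate
6 | rac-5-[1-hydroxy-3-oxo-3-(3,4,5-trimethoxyphenyl)propyl]-2,3-dimethoxyphenyl trifluoromethanesulfonate | COc1cc(C(=O)CC(O)c2cc(OC)c(OC)c(OS(=O)(=O)C(F)(F)F)c2)cc(OC)c1OC | intermediate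
7 | 2,3-dimethoxy-5-[3-oxo-3-(3,4,5-trimethoxyphenyl)propanoyl]phenyl trifluoromethanesulfonate | COc1cc(C(=O)CC(=O)c2cc(OC)c(OC)c(OS(=O)(=O)C(F)(F)F)c2)cc(OC)c1OC | intermediate
8 | 2,3-dimethoxy-5-(6,7,8-trimethoxy-4-oxo-4H-chromen-2-yl)phenyl trifluoromethanesulfonate | COc1cc(-c2cc(=O)c3cc(OC)c(OC)c(OC)c3o2)cc(OS(=O)(=O)C(F)(F)F)c1OC | intermediate
9 | 2-(3-hydroxy-4,5-dimethoxyphenyl)-6,7,8-trimethoxy-4H-chromen-4-one | COc1cc(-c2cc(=O)c3cc(OC)c(OC)c(OC)c3o2)cc(O)c1OC | target

**Total step count:** 5
**Longest linear sequence:** 5 (1 → 3 → 6 → 7 → 8 → 9)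

**Steps most likely to fail**

Step 4 (anodic closure). The electron may be taken from the enol rather than from ring A. That would open the way to intermolecular coupling through the central carbon. Oxidative loss of a methyl group, or continued oxidation of the closed product, may also erode the material balance. The fallback makes the same O1–C8a bond by known halide chemistry.
- Setting out from 4, nuclear bromination with NBS in MeCN should give 1-(2-bromo-3,4,5-trimethoxyphenyl)ethan-1-one F1.
- Deprotonation with LiN(SiMe3)2 in THF at −78 °C gives lithium 1-(2-bromo-3,4,5-trimethoxyphenyl)ethenolate F2.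
- Addition of this enolate to 3 gives rac-5-[3-(2-bromo-3,4,5-trimethoxyphenyl)-1-hydroxy-3-oxopropyl]-2,3-dimethoxyphenyl trifluoromethanesulfonate F3.
- IBX in hot EtOAc oxidises that to 5-[3-(2-bromo-3,4,5-trimethoxyphenyl)-3-oxopropanoyl]-2,3-dimethoxyphenyl trifluoromethanesulfonate F4.
- An intramolecular Ullmann-type O-arylation of the enolate (CuI, 1,10-phenanthroline, K2CO3, DMF, 90 °C), a closure known for 1-(2-haloaryl)-1,3-diketones, then forms ring C and comes back to the route at 8.

Step 5 (triflate removal). Hydroxide may add to C2 of the pyrone faster than to sulfur, and the opened diketone may fragment irreversibly by a retro-Claisen process. The fallback exchanges the C–O bond instead of cleaving the S–O bond and uses no hydroxide.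
- Setting out from 8, Miyaura borylation (B2pin2, PdCl2(dppf), KOAc, 1,4-dioxane, 80 °C) should give 2-[3,4-dimethoxy-5-(4,4,5,5-tetramethyl-1,3,2-dioxaborolan-2-yl)phenyl]-6,7,8-trimethoxy-4H-chromen-4-one F5.
- Oxidation of the C–B bond with NaBO3·4H2O in THF–water at rt comes back to the route at 9.

Step 2 (aldol addition). Three processes may cut into the aldol product:
- retro-aldol cleavage on warming;
- dehydration of the benzylic carbinol during work-up or in the hot oxidation that follows;
- attack of the enolate on the triflate sulfur.

The fallback replaces aldol addition plus oxidation by a C-acylation.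
- Setting out from 3, Pinnick oxidation (NaClO2, NaH2PO4, 2-methyl-2-butene, t-BuOH–water) gives 3,4-dimethoxy-5-[(trifluoromethanesulfonyl)oxy]benzoic acid F6.
- (COCl)2 with catalytic DMF in CH2Cl2 gives 3,4-dimethoxy-5-[(trifluoromethanesulfonyl)oxy]benzoyl chloride F7.
- Soft enolisation of 4 with MgBr2·OEt2 and iPr2NEt in CH2Cl2 at rt in the presence of this acid chloride comes back to the route at 7, so steps 2 and 3 are both bypassed.

**Further compounds**
F1 | step 4 | 1-(2-bromo-3,4,5-trimethoxyphenyl)ethan-1-one | CC(=O)c1cc(OC)c(OC)c(OC)c1Br
F2 | step 4 | lithium 1-(2-bromo-3,4,5-trimethoxyphenyl)ethenolate | C=C(O[Li])c1cc(OC)c(OC)c(OC)c1Br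
F3 | step 4 | rac-5-[3-(2-bromo-3,4,5-trimethoxyphenyl)-1-hydroxy-3-oxopropyl]-2,3-dimethoxyphenyl trifluoromethanesulfonate | COc1cc(C(=O)CC(O)c2cc(OC)c(OC)c(OS(=O)(=O)C(F)(F)F)c2)c(Br)c(OC)c1OC
F4 | step 4 | 5-[3-(2-bromo-3,4,5-trimethoxyphenyl)-3-oxopropanoyl]-2,3-dimethoxyphenyl trifluoromethanesulfonate | COc1cc(C(=O)CC(=O)c2cc(OC)c(OC)c(OS(=O)(=O)C(F)(F)F)c2)c(Br)c(OC)c1OC
F5 | step 5 | 2-[3,4-dimethoxy-5-(4,4,5,5-tetramethyl-1,3,2-dioxaborolan-2-yl)phenyl]-6,7,8-trimethoxy-4H-chromen-4-one | COc1cc(-c2cc(=O)c3cc(OC)c(OC)c(OC)c3o2)cc(B4OC(C)(C)C(C)(C)O4)c1OC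
F6 | step 2 | 3,4-dimethoxy-5-[(trifluoromethanesulfonyl)oxy]benzoic acid | COc1cc(C(=O)O)cc(OS(=O)(=O)C(F)(F)F)c1OC
F7 | step 2 | 3,4-dimethoxy-5-[(trifluoromethanesulfonyl)oxy]benzoyl chloride | COc1cc(C(=O)Cl)cc(OS(=O)(=O)C(F)(F)F)c1OC
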